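**Counting turns.** One count holds while you repeat this run: I take each turn of the enzyme to make one target from one substrate and to leave the enzyme as it was, so a target reading counts turns.

| setting | Monday's | Thursday's | flask |
|---|---|---|---|
| substrate | 10 mM | 10 mM | 10 mM |
| free enzyme | 1.7 µM | 3.4 µM | 1.7 µM |
| temperature | 40 °C | 46 °C | 40 °C |
| remark | the very flask that is asked about, followed so far | run made earlier |  |
| time |  |  | 1.5 h |

| run | time / min | target / % |
|---|---|---|
| Monday's | 3.00 | 16 |
| Monday's | 8.00 | 40 |
| Monday's | 15.0 | 59 |
| Monday's | 25.0 | 74 |
| Monday's | 30.0 | 73 |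
| Monday's | 40.0 | 74 |
| Monday's | 50.0 | 76 |
| Thursday's | 0.833 | 11 |
| Thursday's | 1.33 | 15 |
| Thursday's | 2.00 | 15 |
| Thursday's | 3.00 | 30 |
| Thursday's | 4.00 | 37 |
| Thursday's | 6.00 | 51 |
| Thursday's | 10.0 | 72 |

(scatter of a reading: 2 percentage points)

- oak: at 1.5 h add free enzyme, 100% of the amount charged, then wait 1.5 h
- maple: at 1.5 h raise the temperature by 20 K, then wait 1.5 h
- larch: change nothing and wait 1.5 h more
- birch: at 1.5 h take out 90% of the target then present, then wait 1.5 h

1. target, in percent of the substrate first charged, at 1.5 h
2. what to do for the largest gain in target; "none" if nothing gains more than 2 percentage points (oak / maple / larch / birch / none)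
3. target present, with what was taken out counted in, in percent of the substrate first charged, after oak
4. target present, with what was taken out counted in, in percent of the substrate first charged, after larch

- removed target is counted in
- the numbers in the tables scatter by 2 percentage points (one standard deviation)
- additions bring no volume worth counting

**Bench rule.** The usual rule says a catalyst isn't used up, so conversion simply goes on with time. On Monday's run, 40% at 8.00 min gives a first-order constant of 0.0639 min⁻¹. That constant predicts 61.7% at 15.0 min, where you read 59%, but 95.9% at 50.0 min, where you read 76%.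

**The border.** Monday's readings stand flat from 25.0 min on, at a mean of 74.2%. That is 4370 turns per enzyme charged, the turn capacity, in the field's term the total turnover number. Finishing the substrate takes c(substrate)/c(free enzyme) turns per enzyme: 5880 on Monday, more than the capacity, and 2940 on Thursday, less than it. So if the enzyme stopped, Thursday's run should have room to pass Monday's height. But Thursday's last reading, 72% at 10.0 min, still stands below that height, so Thursday's readings do not show this, and an equilibrium wall stays open. Thursday's run is also warmer than Monday's.

**My reckoning.** Watch for a flat stage with substrate still there. I expect about 74.2% at 1.5 h, and the same after waiting. I bet on the stopped enzyme: oak then brings fresh capacity, so I expect about 100%, and I choose oak.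

**The forecast.** The forecast says “I therefore read the plateau as equilibrium”. It gives 75% now, 75.5% after larch, 75.5% after oak, and chooses birch, so we part on oak and on the choice.

**The result.** The flask gives 74.1% now, 74.1% after larch and 95.2% after oak, and the best choice is oak, gaining 21 percentage points.

    2 free enzyme ⇌ resting dimer, settled at all times (K = 1.60 × 10⁶ M⁻¹, ΔH = −41.0 kJ mol⁻¹)
    free enzyme → spent catalyst (k = 0.221 min⁻¹, Ea = 89.0 kJ mol⁻¹)
    substrate + free enzyme → target + free enzyme, rate k3*[substrate]*[free enzyme]/(1 + ([substrate]/Km3) + ([substrate]/Ksi3)^2) (3.31 mM, 6.17 mM, k = 11100 M⁻¹ s⁻¹, Ea = 20.0 kJ mol⁻¹)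
    free enzyme + target → free enzyme + over-reaction product (k = 4700 M⁻¹ min⁻¹, Ea = 37.0 kJ mol⁻¹)
    free enzyme → unfolded enzyme (k = 0.00923 min⁻¹, Ea = 263 kJ mol⁻¹)
    (constants at 40 °C)

**When it ran.** In the flask, target reached 43.3% at 9.00 min with 54.5% of the catalyst spent. By 45.0 min target stood at 74.1%, with free enzyme at 0.0474%, spent catalyst at 95.9% and substrate at 24.6%. Oak's two doses carry 148% of the charge in turns. The neighbour flask with 0.0043 mM of free enzyme carries 188%, and there substrate fell to 0.030% and target reached 93.8%.

The earlier runs and the new flask were computed for an exercise, and the scatter is random.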